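The 2-pyranone ring is disconnected to dimethyl squarate: its C(=O)–C(OMe)=C(OMe) unit already is C2, C3 and C4 of the ring with both methoxy groups in place, and its second carbonyl carbon becomes C5. One palladium-catalysed operation joins a squarate-derived 4-chlorocyclobutenone, carbon monoxide and a tin-bound methyl group, forming C5–C6 and C6–CH3; the 4-acetylcyclobutenone so formed opens to an acyl vinylketene and recloses through O1–C2 to the fully substituted pyranone. The precursor is racemic 4-chloro-2,3-dimethoxy-4-methylcyclobut-2-en-1-one, two steps from the squarate. Bromination of the 6-methyl group and coupling with an E-alkenylalane then attach the side chain.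

Key step: step 3

Assumption: the tertiary chlorocyclobutenone is moisture-sensitive, so it is carried into the key step without aqueous work-up or chromatography.

Step 1
Reactants: 1 dimethyl squarate; 2 methyllithium
Product: 3 4-hydroxy-2,3-dimethoxy-4-methylcyclobut-2-en-1-one (racemic)
Conditions: MeLi (1.05 equiv), THF, −78 °C; aq NH4Cl at −78 °C
Reagents that add atoms: methyllithium, [Li]C
Why: 1,2-addition of an organolithium to one of the two equivalent carbonyls of a squarate ester at low temperature should stop at the mono-adduct because the lithium alkoxide deactivates the ring, and the new carbinol centre is racemic, which does not matter since it later becomes sp2 C5.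

Step 2
Reactants: 3 4-hydroxy-2,3-dimethoxy-4-methylcyclobut-2-en-1-one; 4 thionyl chloride
Product: 5 4-chloro-2,3-dimethoxy-4-methylcyclobut-2-en-1-one (racemic)
Conditions: SOCl2 (1.1 equiv), pyridine (1.2 equiv), CH2Cl2, −20 to 0 °C; dry pentane, filtration under argon, concentration; used crude
Reagents that add atoms: thionyl chloride, O=S(Cl)Cl
Why: Deoxychlorination of a 4-hydroxycyclobutenone through its chlorosulfite should proceed by ionisation to the stabilised oxocyclobutenyl cation and chloride return at the methyl-bearing carbon, which keeps the dimethoxy enone; water is excluded to prevent hydrolysis, and an allylic shift of chlorine would be harmless because either positional isomer ionises to the same palladium intermediate in step 3.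

Step 3
Reactants: 5 4-chloro-2,3-dimethoxy-4-methylcyclobut-2-en-1-one; 6 carbon monoxide; 7 tetramethylstannane
Product: 10 3,4-dimethoxy-5,6-dimethylpyran-2-one, via 4-acetylcyclobutenone 8 (not isolated), via acyl vinylketene 9 (not isolated)
Conditions: Me4Sn (1.5 equiv), CO (3 atm), Pd(PPh3)4 (5 mol%), dioxane, sealed vessel, 60 °C then 100 °C
Reagents that add atoms: carbon monoxide, [C-]#[O+]; tetramethylstannane, C[Sn](C)(C)C
Why: Zerovalent palladium ionises the activated tertiary allylic C–Cl bond of 5 to an η3-oxocyclobutenyl palladium chloride (the same species whichever allylic position carries chlorine), and CO insertion, methyl transfer from tin and reductive elimination give 8, creating C5–C6 and C6–CH3. The closest known reaction type is the carbonylative Stille coupling of allylic chlorides, which with 4-chlorocyclobutenones is known to deliver 2-pyranones directly. On heating, 8 opens by conrotatory 4π electrocyclic cleavage of its C1–C4 ring bond (cyclobutenone numbering) to acyl vinylketene 9, and the pyranone ring closes by 6π oxa-electrocyclisation of the acetyl oxygen onto the ketene carbon (O1–C2); ring opening is reversible and an acyl group prefers inward rotation, so all material should drain through the E isomer that can cyclise. No stereocentre is formed, the racemic centre of 5 and 8 becoming sp2 C5. The step needs acyl delivery to the methyl-bearing rather than the methoxy-bearing allyl terminus and CO uptake ahead of direct methyl transfer: the first is favoured because bonding at the methyl-bearing carbon keeps both methoxy groups on the enone π system, whereas the alternative would place a methoxy group on an sp3 carbon between two carbonyls, and the second by CO pressure together with the slow transmetalation of Me4Sn. This terminus preference is untested for a fully substituted dimethoxy system and is the one real risk of the route.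

Step 4
Reactants: 10 3,4-dimethoxy-5,6-dimethylpyran-2-one; 11 lithium bis(trimethylsilyl)amide; 12 1,2-dibromo-1,1,2,2-tetrachloroethane
Product: 14 6-(bromomethyl)-3,4-dimethoxy-5-methylpyran-2-one, via lithium dienolate 13 (not isolated)
Conditions: LiN(SiMe3)2 (1.05 equiv), THF, −78 °C; then cannulation into BrCCl2CCl2Br (1.5 equiv), THF, −78 °C
Reagents that add atoms: 1,2-dibromo-1,1,2,2-tetrachloroethane, BrC(Cl)(Cl)C(Cl)(Cl)Br
Why: The 6-methyl group is the vinylogous α-position of the lactone carbonyl while the 5-methyl group is only cross-conjugated, so deprotonation should be selective, and bromination of the extended enolate with a positive-bromine donor (enolate halogenation) should occur at the exocyclic carbon, with inverse addition limiting over-bromination and self-alkylation.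

Step 5
Reactants: 15 (6-bromohexyl)benzene; 16 lithium acetylide–ethylenediamine complex
Product: 17 oct-7-yn-1-ylbenzene (8-phenyloct-1-yne)
Conditions: LiC≡CH·H2NCH2CH2NH2 (1.5 equiv), DMSO, 10 °C to rt
Reagents that add atoms: lithium acetylide–ethylenediamine complex, [Li]C#C.NCCN
Why: SN2 alkylation of lithium acetylide by an unhindered primary bromide in DMSO is the standard two-carbon extension to a terminal alkyne.

Step 6
Reactants: 17 oct-7-yn-1-ylbenzene; 18 trimethylaluminium; 14 6-(bromomethyl)-3,4-dimethoxy-5-methylpyran-2-one
Product: 20 lehualide E, via E-alkenylalane 19 (not isolated)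
Conditions: AlMe3 (2.5 equiv per alkyne), Cp2ZrCl2 (0.3 equiv), CH2Cl2, 0 °C to rt; excess AlMe3 removed in vacuo; then 14 (0.7 equiv), Pd(PPh3)4 (5 mol%), THF, 0 °C to rt
Reagents that add atoms: trimethylaluminium, C[Al](C)C
Why: Zirconium-catalysed syn-carboalumination of the terminal alkyne (Negishi carboalumination) places methyl on the internal carbon cis to aluminium on the terminal carbon, which fixes the E geometry, and palladium-catalysed cross-coupling of the alkenylalane with the allylic-type bromide (Negishi coupling) should form the CH2–CH= bond with retention of that geometry.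

Compound list
1 | dimethyl squarate (3,4-dimethoxycyclobut-3-ene-1,2-dione) | COC1=C(OC)C(=O)C1=O | starting material
2 | methyllithium | [Li]C | starting material
3 | 4-hydroxy-2,3-dimethoxy-4-methylcyclobut-2-en-1-one (racemic) | COC1=C(OC)C(C)(O)C1=O | intermediate
4 | thionyl chloride | O=S(Cl)Cl | starting material
5 | 4-chloro-2,3-dimethoxy-4-methylcyclobut-2-en-1-one (racemic) | COC1=C(OC)C(C)(Cl)C1=O | intermediate
6 | carbon monoxide | [C-]#[O+] | starting material
7 | tetramethylstannane | C[Sn](C)(C)C | starting material
8 | 4-acetyl-2,3-dimethoxy-4-methylcyclobut-2-en-1-one (racemic, not isolated) | COC1=C(OC)C(C)(C(C)=O)C1=O | intermediate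
9 | (3E)-2,3-dimethoxy-4-methylhexa-1,3-diene-1,5-dione (acyl vinylketene, not isolated) | O=C=C(OC)/C(OC)=C(C)\C(C)=O | intermediate
10 | 3,4-dimethoxy-5,6-dimethylpyran-2-one | COc1c(C)c(C)oc(=O)c1OC | intermediate
11 | lithium bis(trimethylsilyl)amide | [Li]N([Si](C)(C)C)[Si](C)(C)C | starting material
12 | 1,2-dibromo-1,1,2,2-tetrachloroethane | BrC(Cl)(Cl)C(Cl)(Cl)Br | starting material
13 | lithium 3,4-dimethoxy-5-methyl-6-methylidene-6H-pyran-2-olate (lithium dienolate, not isolated) | C=C1OC(O[Li])=C(OC)C(OC)=C1C | intermediate
14 | 6-(bromomethyl)-3,4-dimethoxy-5-methylpyran-2-one | COc1c(C)c(CBr)oc(=O)c1OC | intermediate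
15 | (6-bromohexyl)benzene | BrCCCCCCc1ccccc1 | starting material
16 | lithium acetylide–ethylenediamine complex | [Li]C#C.NCCN | starting material
17 | oct-7-yn-1-ylbenzene (8-phenyloct-1-yne) | C#CCCCCCCc1ccccc1 | intermediate
18 | trimethylaluminium | C[Al](C)C | starting material
19 | (E)-dimethyl(2-methyl-8-phenyloct-1-en-1-yl)alane (not isolated) | C[Al](C)/C=C(\C)CCCCCCc1ccccc1 | intermediate
20 | lehualide E, 3,4-dimethoxy-5-methyl-6-[(2E)-3-methyl-9-phenylnon-2-en-1-yl]pyran-2-one | COc1c(C)c(C/C=C(\C)CCCCCCc2ccccc2)oc(=O)c1OC | target

Total step count: 6. Longest linear sequence: 5 steps (steps 1, 2, 3, 4 and 6, from dimethyl squarate); step 5 supplies the side chain convergently.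

Steps most likely to fail

Step 3. The acyl group may be delivered to the methoxy-bearing allyl terminus, or methyl may couple before CO is taken up, so that the wrong substitution pattern or a non-carbonylated ring results. The fallback sets out from dimethyl squarate 1 and leaves the C5 methyl group out of the ring expansion, adding it afterwards. Reduction of 1 with LiAlH(OtBu)3 (THF, −78 °C) should give 4-hydroxy-2,3-dimethoxycyclobut-2-en-1-one F1, and SOCl2/pyridine the secondary chloride 4-chloro-2,3-dimethoxycyclobut-2-en-1-one F2. Its allyl termini (CH against C–OMe) differ sterically in the sense for which this carbonylative coupling is established. The CO/Me4Sn/Pd(PPh3)4 conditions of step 3 should then give 3,4-dimethoxy-6-methylpyran-2-one F3. Electrophilic bromination at the only free ring position (NBS, MeCN, dark) should give 5-bromo-3,4-dimethoxy-6-methylpyran-2-one F4, and Suzuki–Miyaura methylation (trimethylboroxine, PdCl2(dppf), K2CO3, dioxane, 90 °C) comes back to the route at pyranone 10.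

Step 2. The tertiary chloride may ionise during formation or handling, with loss of a methoxy group by hydrolysis or with decomposition on concentration. The fallback sets out from alcohol 3 and bypasses chloride 5. Acetylation (Ac2O, Et3N, DMAP, CH2Cl2, 0 °C) should give the far less ionisable, purifiable allylic ester 2,3-dimethoxy-1-methyl-4-oxocyclobut-2-en-1-yl acetate F5. Zerovalent palladium ionises allylic acetates in the same sense as chlorides (Tsuji–Trost-type oxidative addition), so F5 is submitted, with LiCl as additive, to the CO/Me4Sn conditions of step 3 and comes back to the route at pyranone 10.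

Step 4. Proton exchange between the product and unreacted dienolate may lead to over-bromination, and the dienolate may be alkylated by the product (dimerisation). The fallback sets out from pyranone 10 and functionalises the methyl group by oxidation instead of anion chemistry. Riley oxidation (SeO2, dioxane, sealed tube, 150 °C) of the activated 6-methyl group should give 4,5-dimethoxy-3-methyl-6-oxo-6H-pyran-2-carbaldehyde F6. NaBH4 (MeOH, −20 °C) should reduce the aldehyde to 6-(hydroxymethyl)-3,4-dimethoxy-5-methylpyran-2-one F7, and Appel bromination (CBr4, PPh3, CH2Cl2, 0 °C) comes back to the route at bromide 14.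

Further compounds
F1 | step 3 | 4-hydroxy-2,3-dimethoxycyclobut-2-en-1-one (racemic) | COC1=C(OC)C(O)C1=O
F2 | step 3 | 4-chloro-2,3-dimethoxycyclobut-2-en-1-one (racemic) | COC1=C(OC)C(Cl)C1=O
F3 | step 3 | 3,4-dimethoxy-6-methylpyran-2-one | COc1cc(C)oc(=O)c1OC
F4 | step 3 | 5-bromo-3,4-dimethoxy-6-methylpyran-2-one | COc1c(Br)c(C)oc(=O)c1OC
F5 | step 2 | 2,3-dimethoxy-1-methyl-4-oxocyclobut-2-en-1-yl acetate (racemic) | COC1=C(OC)C(C)(OC(C)=O)C1=O
F6 | step 4 | 4,5-dimethoxy-3-methyl-6-oxo-6H-pyran-2-carbaldehyde | COc1c(C)c(C=O)oc(=O)c1OC
F7 | step 4 | 6-(hydroxymethyl)-3,4-dimethoxy-5-methylpyran-2-one | COc1c(C)c(CO)oc(=O)c1OC
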